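**Retrosynthetic overview**

1. Target 34 ← selective C2 acetylation of diol acid 33 ← C8 methylation of an enol triflate and cleavage of the C4 vinyl group to the C19 aldehyde ← enone 26.
2. Enone 26 ← (desilylation, loss of benzenesulfinate) cycloadduct 24 ← intramolecular Diels–Alder reaction of the acyclic trienyl sulfone 23, which forms C6–C7 and C5–C10 and closes rings A and B in the same operation.
3. Enabling feature: ring B is a cyclohexene in which C7–C8–C9–C10 becomes a diene once the C7=C8 olefin is moved to C8=C9 as a C8 silyl enol ether, with C5–C6 as the dienophile. C5 and C10 are the two atoms shared with ring A, so the C1–C2–C3–C4 chain (cis-2,3-diol as a temporary dioxolane, quaternary C4) is a four-atom tether. The C8 oxygen later sets C9–H and returns the C7=C8 olefin; the C6 sulfonyl activator leaves as sulfinate.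
4. Triene 23 ← keto aldehyde 11 (pentynol carbometalation/iodination, then Negishi coupling with the C11–C15 side chain from 3-methylglutarate) + allylboronate 15 (C4, C5, C18, C19); C2 by D-proline α-oxygenation, C3/C4 by allylboration.
5. Ring order: rings A and B are formed together in step 15; the dioxolane is made in step 10 and removed in step 21.

Key step: step 15

Remark: labdane numbering is used throughout (ring carbons C1–C10, side chain C11–C16, C17 on C8, C18 = methyl and C19 = formyl carbon on C4, C20 on C10); compounds 1, 4, 5 and 12 are taken as catalogue chemicals.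

**Step 1**
Reactants: 1 (3R)-5-methoxy-3-methyl-5-oxopentanoic acid (methyl hydrogen (R)-3-methylglutarate)
Product: 2 methyl (3R)-5-hydroxy-3-methylpentanoate
Conditions: BH3·SMe2, THF, 0 °C → rt; MeOH quench; used crude
Reagents that add atoms: none
Why: Chemoselective borane reduction of a carboxylic acid in the presence of an ester turns only the free acid terminus into the C11 carbinol and leaves the C13 stereocenter untouched.

**Step 2**
Reactants: 2 methyl (3R)-5-hydroxy-3-methylpentanoate
Product: 3 methyl (3S)-5-iodo-3-methylpentanoate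
Conditions: I2, PPh3, imidazole, CH2Cl2, 0 °C → rt
Reagents that add atoms: iodine, II
Why: Appel-type iodination converts the primary alcohol into the iodide by SN2 displacement without touching C13 (the descriptor changes only through the priority rules).

**Step 3**
Reactants: 4 pent-3-yn-2-ol (racemic); 5 [2-(1,3-dioxolan-2-yl)ethyl]magnesium bromide
Product: 7 (3Z)-6-(1,3-dioxolan-2-yl)-3-iodo-4-methylhex-3-en-2-ol (racemic at the carbinol), via alkenylmagnesium bromide 6 (not isolated)
Conditions: 5 (4 equiv), Fe(acac)3 (15 mol%), THF, −78 → 0 °C; then I2, −78 °C → rt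
Reagents that add atoms: iodine, II
Why: Alkoxide-directed, iron-catalysed syn-carbomagnesiation of a propargylic alcohol should deliver the alkyl group to the distal alkyne carbon (C10) and magnesium to the proximal one (C9), and iodinolysis with retention then fixes the tetrasubstituted olefin with the C1 chain cis to iodine and the C20 methyl cis to C8.

**Step 4**
Reactants: 7 (3Z)-6-(1,3-dioxolan-2-yl)-3-iodo-4-methylhex-3-en-2-ol
Product: 8 (3Z)-6-(1,3-dioxolan-2-yl)-3-iodo-4-methylhex-3-en-2-one
Conditions: Dess–Martin periodinane, NaHCO3, CH2Cl2, 0 °C → rt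
Reagents that add atoms: none
Why: Buffered Dess–Martin oxidation of the secondary allylic alcohol should give the α-iodo enone without isomerising the olefin or opening the dioxolane, and it removes the racemic carbinol centre.

**Step 5**
Reactants: 3 methyl (3S)-5-iodo-3-methylpentanoate; 8 (3Z)-6-(1,3-dioxolan-2-yl)-3-iodo-4-methylhex-3-en-2-one
Product: 10 methyl (3R,6E)-6-acetyl-9-(1,3-dioxolan-2-yl)-3,7-dimethylnon-6-enoate, via alkylzinc iodide 9 (not isolated)
Conditions: 3, Zn dust, LiCl, THF, 40 °C; then 8, Pd2(dba)3 (2.5 mol%), SPhos (10 mol%), THF, rt → 40 °C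
Reagents that add atoms: none
Why: Direct zinc insertion into the primary iodide tolerates the ester, and Negishi sp3–sp2 coupling of an α-iodo enone proceeds with retention of olefin geometry, so the side chain (C11) ends cis to the C1 chain and the acetyl group (C8) cis to C20.

**Step 6**
Reactants: 10 methyl (3R,6E)-6-acetyl-9-(1,3-dioxolan-2-yl)-3,7-dimethylnon-6-enoate
Product: 11 methyl (3R,6E)-6-acetyl-3,7-dimethyl-10-oxodec-6-enoate
Conditions: 1 M HCl, THF, rt
Reagents that add atoms: water, O
Why: Acid-catalysed acetal hydrolysis frees the C3 aldehyde while the ester and the tetrasubstituted enone are stable, and the E geometry holds C2 away from the ketone so no intramolecular aldol can follow.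

**Step 7**
Reactants: 12 (2E)-3-iodo-2-methylprop-2-en-1-ol
Product: 13 tert-butyl{[(2E)-3-iodo-2-methylprop-2-en-1-yl]oxy}dimethylsilane
Conditions: TBSCl, imidazole, CH2Cl2, rt
Reagents that add atoms: tert-butyldimethylsilyl chloride, CC(C)(C)[Si](C)(C)Cl
Why: Standard silylation of the primary allylic alcohol leaves the vinyl iodide geometry unchanged.

**Step 8**
Reactants: 13 tert-butyl{[(2E)-3-iodo-2-methylprop-2-en-1-yl]oxy}dimethylsilane
Product: 15 tert-butyldimethyl{[(2E)-2-methyl-4-(4,4,5,5-tetramethyl-1,3,2-dioxaborolan-2-yl)but-2-en-1-yl]oxy}silane, via alkenyllithium 14 (not isolated)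
Conditions: t-BuLi (2.1 equiv), Et2O, −78 °C; then ClCH2B(pin), −78 °C → rt
Reagents that add atoms: 2-(chloromethyl)-4,4,5,5-tetramethyl-1,3,2-dioxaborolane, ClCB1OC(C)(C)C(C)(C)O1
Why: Iodine–lithium exchange retains the olefin geometry and the borate formed with the chloromethylboronate undergoes 1,2-migration of the alkenyl group with loss of chloride (Matteson homologation), giving the E γ,γ-disubstituted allylboronate.

**Step 9**
Reactants: 11 methyl (3R,6E)-6-acetyl-3,7-dimethyl-10-oxodec-6-enoate; 15 (E)-allylboronate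
Product: 17 methyl (3R,6E,9S,10R,11S)-6-acetyl-9-(anilinooxy)-11-({[tert-butyl(dimethyl)silyl]oxy}methyl)-10-hydroxy-3,7,11-trimethyltrideca-6,12-dienoate, via α-anilinooxy aldehyde 16 (not isolated)
Conditions: D-proline (20 mol%), PhNO (1.1 equiv), CHCl3, 4 °C; then 15 (1.5 equiv), 4 °C → rt; aq. NaHCO3
Reagents that add atoms: nitrosobenzene, O=Nc1ccccc1
Why: Enamine catalysis by D-proline should direct the nitroso aldol (α-aminoxylation) to the face that gives the 2S aldehyde, and the allylboration then passes through a chair Zimmerman–Traxler transition state anti to the C2 oxygen (Cornforth/Felkin–Anh control, reinforced by the Z methyl of the reagent), with the E CH2OTBS group ending anti and the Z methyl syn to the new C3 hydroxyl, which sets C3 and the quaternary C4.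

**Step 10**
Reactants: 17 homoallylic alcohol
Product: 19 acetonide of diol 18 (cis-4,5-disubstituted 2,2-dimethyl-1,3-dioxolane across O2 and O3; C5–OTBS kept), via 2,3-diol 18 (not isolated)
Conditions: Zn dust, AcOH/THF, rt; filter, concentrate; then 2,2-dimethoxypropane, PPTS (cat.), CH2Cl2, rt
Reagents that add atoms: 2,2-dimethoxypropane, COC(C)(C)OC
Why: Zinc in acetic acid cleaves the weak N–O bond reductively, and acid-catalysed transketalisation then closes the dioxolane on the only free 1,2-diol because O5 is still silylated; no stereocenter is touched.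

**Step 11**
Reactants: 19 acetonide
Product: 20 primary alcohol (19 with C5–OH in place of C5–OTBS)
Conditions: TBAF, THF, 0 °C → rt
Reagents that add atoms: none
Why: Fluoride-mediated desilylation of the primary silyl ether leaves the acetonide, ester and tetrasubstituted enone intact.

**Step 12**
Reactants: 20 primary alcohol
Product: 21 aldehyde (C5 formyl on the quaternary C4)
Conditions: Dess–Martin periodinane, NaHCO3, CH2Cl2, rt
Reagents that add atoms: none
Why: Dess–Martin oxidation gives a non-enolisable α-quaternary aldehyde, so nothing can epimerise.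

**Step 13**
Reactants: 21 aldehyde
Product: 22 (E)-vinyl sulfone (C5=C6–SO2Ph on C4)
Conditions: (EtO)2P(O)CH2SO2Ph, NaH, THF, 0 °C; then 21, 0 °C → rt
Reagents that add atoms: diethyl [(phenylsulfonyl)methyl]phosphonate, CCOP(=O)(CS(=O)(=O)c1ccccc1)OCC
Why: Horner–Wadsworth–Emmons olefination with the sulfonyl-stabilised phosphonate anion should react with the aldehyde far faster than with the hindered methyl ketone and give the E vinyl sulfone.

**Step 14**
Reactants: 22 (E)-vinyl sulfone
Product: 23 2-(tert-butyldimethylsilyloxy)-1,3-diene (C7=C8(OTBS)–C9=C10) bearing the vinyl sulfone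
Conditions: TBSOTf, Et3N, CH2Cl2, −78 → 0 °C; filtration through Et3N-deactivated silica
Reagents that add atoms: tert-butyldimethylsilyl trifluoromethanesulfonate, CC(C)(C)[Si](C)(C)OS(=O)(=O)C(F)(F)F
Why: Soft enolisation (silyl triflate/amine) of the methyl ketone removes the kinetically most accessible α′ proton at C7 and gives the cross-conjugated silyl dienol ether without disturbing the C9=C10 geometry.

**Step 15**
Reactants: 23 silyloxy diene vinyl sulfone
Product: 24 trans-fused cycloadduct (ring A with the cis-2,3-acetonide and C4 methyl/vinyl; ring B with the C8=C9 silyl enol ether and C6 phenylsulfonyl)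
Conditions: PhMe (0.005 M), BHT (cat.), Et3N (trace), sealed tube, 150 °C
Reagents that add atoms: none
Why: A thermal intramolecular [4+2] cycloaddition of the electron-rich 2-silyloxy diene (C7=C8–C9=C10) with the E vinyl sulfone (C5=C6) forms C6–C7 and C5–C10 in one concerted, asynchronous, suprafacial event; the closest known reaction types are intramolecular Diels–Alder reactions of 1-sulfonyl-1,7,9-decatrienes and Diels–Alder reactions of 2-silyloxy dienes with vinyl sulfones. Ring B is closed as the new cyclohexene of the cycloaddition and ring A by the C5–C10 bond across the four-atom C1–C4 tether, that is, fused closure of a 1,7,9-decatriene with the tether on the E position of C10. C10 (quaternary, methyl from the Z position of the diene terminus) and C5 are set together: trans ring fusion should follow from the anti, chair-like tether transition state in which the sulfonyl group of the E dienophile is endo, and the diene face is fixed by the C2/C3/C4 stereotriad, because only one chair keeps the C2 oxygen equatorial and puts the C4 vinyl group, not C2–O together with the C4 methyl, syn-axial to the developing C10 methyl. C6 follows from the E geometry and is erased in step 16. The step needs trans/cis and facial selectivity, secured by the cis-dioxolane, the quaternary C4 and the endo preference, and chemoselectivity for the sulfonyl-activated olefin over the unactivated C4 vinyl group, secured by the activation.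

**Step 16**
Reactants: 24 cycloadduct
Product: 26 enone (C6=C7–C8=O; 9-H trans to the C10 methyl), via β-sulfonyl ketone 25 (not isolated)
Conditions: TBAF, AcOH, THF, 0 °C; then DBU, CH2Cl2, rt
Reagents that add atoms: none
Why: Buffered fluoride cleaves the silyl enol ether and the enolate is protonated at C9 on the face opposite the C20 methyl (axial protonation, which is also the thermodynamically preferred equatorial side chain), after which DBU effects E1cB loss of benzenesulfinate from the β-sulfonyl ketone.

**Step 17**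
Reactants: 26 enone
Product: 28 C7=C8 enol triflate, via lithium enolate 27 (not isolated)
Conditions: LiBH(s-Bu)3 (1.1 equiv), THF, −78 °C; then PhNTf2, −78 → 0 °C
Reagents that add atoms: N-phenylbis(trifluoromethanesulfonimide), O=S(=O)(N(c1ccccc1)S(=O)(=O)C(F)(F)F)C(F)(F)F
Why: Conjugate hydride reduction of the β-unsubstituted cyclohexenone gives the C7=C8 enolate regiospecifically, and O-sulfonylation traps it as the enol triflate without deprotonating C9.

**Step 18**
Reactants: 28 enol triflate
Product: 30 C19 aldehyde (C4 vinyl cleaved to formyl; enol triflate kept), via secondary ozonide 29 (not isolated)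
Conditions: O3, CH2Cl2, −78 °C (Sudan Red 7B end point); then PPh3, −78 °C → rt
Reagents that add atoms: ozone, [O-][O+]=O
Why: Ozonolysis is electrophilic, so the monosubstituted C4 vinyl group should be cleaved well before the electron-poor enol triflate olefin, and reductive work-up gives the aldehyde with the C4 configuration unchanged.

**Step 19**
Reactants: 30 aldehyde enol triflate
Product: 31 methyl ester acetonide with C8 methyl and C7=C8 olefin
Conditions: (MeBO)3, Pd(dppf)Cl2 (5 mol%), K3PO4, 1,4-dioxane, 80 °C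
Reagents that add atoms: trimethylboroxine, CB1OB(C)OB(C)O1
Why: Suzuki–Miyaura coupling of the enol triflate with a methylboron reagent installs C17 with the olefin fixed at C7=C8, and the non-enolisable aldehyde, ester and acetonide tolerate the mild base.

**Step 20**
Reactants: 31 methyl ester
Product: 32 carboxylic acid acetonide
Conditions: LiOH, THF/MeOH/H2O, rt; then 1 M HCl to pH 4
Reagents that add atoms: lithium hydroxide, [Li+].[OH-]
Why: Ester saponification is safe here because O3 is still ketal-protected, so the β-oxy aldehyde cannot undergo retro-aldol cleavage, and it has no α-hydrogen.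

**Step 21**
Reactants: 32 carboxylic acid acetonide
Product: 33 2,3-diol acid
Conditions: AcOH/H2O (4:1), 45 °C
Reagents that add atoms: none
Why: Mild acid-catalysed ketal hydrolysis removes the cis-fused acetonide under conditions the trisubstituted C7=C8 olefin should survive.

**Step 22**
Reactants: 33 2,3-diol acid
Product: 34 CNP0180877.1, (2S,3R,4S,5S,9R,10S,13R)-2-acetoxy-3-hydroxy-19-oxolabd-7-en-15-oic acid
Conditions: Ac2O (1.2 equiv), pyridine, CH2Cl2, 0 °C; aq. work-up
Reagents that add atoms: acetic anhydride, CC(=O)OC(C)=O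
Why: Sterically controlled monoacylation should take the equatorial C2 hydroxyl, since the axial C3 hydroxyl next to the quaternary C4 is strongly hindered, and any mixed anhydride at C15 is hydrolysed on work-up.

**Compound list**

1 | (3R)-5-methoxy-3-methyl-5-oxopentanoic acid | COC(=O)C[C@H](C)CC(=O)O | starting material
2 | methyl (3R)-5-hydroxy-3-methylpentanoate | COC(=O)C[C@H](C)CCO | intermediate
3 | methyl (3S)-5-iodo-3-methylpentanoate | COC(=O)C[C@H](C)CCI | intermediate
4 | pent-3-yn-2-ol (racemic) | CC#CC(C)O | starting material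
5 | [2-(1,3-dioxolan-2-yl)ethyl]magnesium bromide | Br[Mg]CCC1OCCO1 | starting material
6 | alkenylmagnesium bromide (bromomagnesium alkoxide, Mg on C9 cis to the C1 chain; not isolated) | CC(O[Mg]Br)/C([Mg]Br)=C(C)/CCC1OCCO1 | intermediate
7 | (3Z)-6-(1,3-dioxolan-2-yl)-3-iodo-4-methylhex-3-en-2-ol (racemic) | CC(O)/C(I)=C(C)/CCC1OCCO1 | intermediate
8 | (3Z)-6-(1,3-dioxolan-2-yl)-3-iodo-4-methylhex-3-en-2-one | CC(=O)/C(I)=C(C)/CCC1OCCO1 | intermediate
9 | [(3S)-5-methoxy-3-methyl-5-oxopentyl]zinc iodide (not isolated) | COC(=O)C[C@H](C)CC[Zn]I | intermediate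
10 | methyl (3R,6E)-6-acetyl-9-(1,3-dioxolan-2-yl)-3,7-dimethylnon-6-enoate | CC(=O)/C(CC[C@@H](C)CC(=O)OC)=C(C)/CCC1OCCO1 | intermediate
11 | methyl (3R,6E)-6-acetyl-3,7-dimethyl-10-oxodec-6-enoate | CC(=O)/C(CC[C@@H](C)CC(=O)OC)=C(C)/CCC=O | intermediate
12 | (2E)-3-iodo-2-methylprop-2-en-1-ol | I/C=C(\C)CO | starting material
13 | tert-butyl{[(2E)-3-iodo-2-methylprop-2-en-1-yl]oxy}dimethylsilane | I/C=C(\C)CO[Si](C)(C)C(C)(C)C | intermediate
14 | (E)-alkenyllithium from 13 (not isolated) | [Li]/C=C(\C)CO[Si](C)(C)C(C)(C)C | intermediate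
15 | tert-butyldimethyl{[(2E)-2-methyl-4-(4,4,5,5-tetramethyl-1,3,2-dioxaborolan-2-yl)but-2-en-1-yl]oxy}silane | CC1(C)OB(C/C=C(\C)CO[Si](C)(C)C(C)(C)C)OC1(C)C | intermediate
16 | methyl (3R,6E,9S)-6-acetyl-9-(anilinooxy)-3,7-dimethyl-10-oxodec-6-enoate (not isolated) | CC(=O)/C(CC[C@@H](C)CC(=O)OC)=C(C)/C[C@H](ONc1ccccc1)C=O | intermediate
17 | methyl (3R,6E,9S,10R,11S)-6-acetyl-9-(anilinooxy)-11-({[tert-butyl(dimethyl)silyl]oxy}methyl)-10-hydroxy-3,7,11-trimethyltrideca-6,12-dienoate | CC(=O)/C(CC[C@@H](C)CC(=O)OC)=C(C)/C[C@H](ONc1ccccc1)[C@H](O)[C@@](C)(C=C)CO[Si](C)(C)C(C)(C)C | intermediate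
18 | methyl (3R,6E,9S,10R,11S)-6-acetyl-11-({[tert-butyl(dimethyl)silyl]oxy}methyl)-9,10-dihydroxy-3,7,11-trimethyltrideca-6,12-dienoate (not isolated) | CC(=O)/C(CC[C@@H](C)CC(=O)OC)=C(C)/C[C@H](O)[C@H](O)[C@@](C)(C=C)CO[Si](C)(C)C(C)(C)C | intermediate
19 | acetonide of 18: cis-4,5-disubstituted 2,2-dimethyl-1,3-dioxolane (C2 S, C3 R, C4 S), C5–OTBS | CC(=O)/C(CC[C@@H](C)CC(=O)OC)=C(C)/C[C@@H]1OC(C)(C)O[C@@H]1[C@@](C)(C=C)CO[Si](C)(C)C(C)(C)C | intermediate
20 | 19 with free C5 primary alcohol | CC(=O)/C(CC[C@@H](C)CC(=O)OC)=C(C)/C[C@@H]1OC(C)(C)O[C@@H]1[C@@](C)(C=C)CO | intermediate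
21 | 20 oxidised to the C5 aldehyde (α-quaternary) | CC(=O)/C(CC[C@@H](C)CC(=O)OC)=C(C)/C[C@@H]1OC(C)(C)O[C@@H]1[C@@](C)(C=C)C=O | intermediate
22 | (E)-vinyl sulfone: C4 bears methyl, vinyl and (E)-2-(phenylsulfonyl)ethenyl | CC(=O)/C(CC[C@@H](C)CC(=O)OC)=C(C)/C[C@@H]1OC(C)(C)O[C@@H]1[C@@](C)(C=C)/C=C/S(=O)(=O)c1ccccc1 | intermediate
23 | 2-(tert-butyldimethylsilyloxy) diene of 22 (C7=C8(OTBS)–C9=C10, C1 trans to C8) | C=C(O[Si](C)(C)C(C)(C)C)/C(CC[C@@H](C)CC(=O)OC)=C(C)/C[C@@H]1OC(C)(C)O[C@@H]1[C@@](C)(C=C)/C=C/S(=O)(=O)c1ccccc1 | intermediate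
24 | trans-fused cycloadduct: 2,3-cis-acetonide, C4 methyl/vinyl (vinyl cis to C20), C6 phenylsulfonyl cis to H5, C8=C9 silyl enol ether, side-chain methyl ester | CC1(C)O[C@H]2C[C@@]3(C)C(CC[C@@H](C)CC(=O)OC)=C(O[Si](C)(C)C(C)(C)C)C[C@@H](S(=O)(=O)c4ccccc4)[C@@H]3[C@](C)(C=C)[C@H]2O1 | intermediate
25 | 6-phenylsulfonyl 8-ketone (9-H trans to C20; not isolated) | CC1(C)O[C@H]2C[C@@]3(C)[C@H](CC[C@@H](C)CC(=O)OC)C(=O)C[C@@H](S(=O)(=O)c4ccccc4)[C@@H]3[C@](C)(C=C)[C@H]2O1 | intermediate
26 | 6-en-8-one (trans-fused, side chain cis to C20) | CC1(C)O[C@H]2C[C@@]3(C)[C@H](CC[C@@H](C)CC(=O)OC)C(=O)C=C[C@@H]3[C@](C)(C=C)[C@H]2O1 | intermediate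
27 | lithium C7=C8 enolate (not isolated) | CC1(C)O[C@H]2C[C@@]3(C)[C@H](CC[C@@H](C)CC(=O)OC)C(O[Li])=CC[C@@H]3[C@](C)(C=C)[C@H]2O1 | intermediate
28 | C7=C8 enol triflate | CC1(C)O[C@H]2C[C@@]3(C)[C@H](CC[C@@H](C)CC(=O)OC)C(OS(=O)(=O)C(F)(F)F)=CC[C@@H]3[C@](C)(C=C)[C@H]2O1 | intermediate
29 | secondary ozonide of the C4 vinyl group (1,2,4-trioxolane, epimers at the ring carbon; not isolated) | CC1(C)O[C@H]2C[C@@]3(C)[C@H](CC[C@@H](C)CC(=O)OC)C(OS(=O)(=O)C(F)(F)F)=CC[C@@H]3[C@](C)(C4OCOO4)[C@H]2O1 | intermediate
30 | C19 aldehyde, C7=C8 enol triflate | CC1(C)O[C@H]2C[C@@]3(C)[C@H](CC[C@@H](C)CC(=O)OC)C(OS(=O)(=O)C(F)(F)F)=CC[C@@H]3[C@](C)(C=O)[C@H]2O1 | intermediate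
31 | methyl 2,3-O-isopropylidene-19-oxolabd-7-en-15-oate (target skeleton) | CC1(C)O[C@H]2C[C@@]3(C)[C@H](CC[C@@H](C)CC(=O)OC)C(C)=CC[C@@H]3[C@](C)(C=O)[C@H]2O1 | intermediate
32 | 2,3-O-isopropylidene-19-oxolabd-7-en-15-oic acid | CC1(C)O[C@H]2C[C@@]3(C)[C@H](CC[C@@H](C)CC(=O)O)C(C)=CC[C@@H]3[C@](C)(C=O)[C@H]2O1 | intermediate
33 | 2,3-dihydroxy-19-oxolabd-7-en-15-oic acid (2,3-cis-diol) | O[C@H]1C[C@@]2(C)[C@H](CC[C@@H](C)CC(=O)O)C(C)=CC[C@@H]2[C@](C)(C=O)[C@H]1O | intermediate
34 | CNP0180877.1, (2S,3R,4S,5S,9R,10S,13R)-2-acetoxy-3-hydroxy-19-oxolabd-7-en-15-oic acid | CC(=O)O[C@H]1C[C@@]2(C)[C@H](CC[C@@H](C)CC(=O)O)C(C)=CC[C@@H]2[C@](C)(C=O)[C@H]1O | target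

**Step count and risks**

Total step count: 22. Longest linear sequence: 18 steps (steps 3–6 and 9–22 from 4; the same count from 1 through steps 1, 2, 5, 6 and 9–22).

Steps most likely to fail:

1. Step 15. The cycloaddition may be too slow at temperatures the silyl dienol ether survives, because the Z methyl on C10 hinders the s-cis diene and opens a competing [1,5]-hydrogen shift; the ring fusion may also form with poor trans/cis selectivity. The fallback sets out from aldehyde 21 and returns at enone 26. Aldehyde 21 is condensed with nitromethane (Henry reaction, tetramethylguanidine cat.) to the nitro alcohol F1, which is dehydrated (MsCl, Et3N) to the (E)-nitroalkene F2. TBSOTf/Et3N gives the silyloxy diene F3, whose much more electrophilic nitroalkene should cyclise near 80 °C in benzene to the nitro cycloadduct F4. TBAF/AcOH and then DBU remove the silyl group and eliminate nitrous acid to give 26.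

2. Step 3. β-Hydride elimination from the alkyl–iron intermediate may lead to hydrometalation instead of carbometalation, or regiocontrol across the alkyne may be lost. The fallback sets out from Grignard reagent 5 and returns at iodo enone 8. But-2-ynoic acid is converted into N-methoxy-N-methylbut-2-ynamide F5 (EDC, MeNHOMe·HCl). The organocopper reagent from 5 and CuBr·SMe2 adds syn to F5 at −78 °C, and the alkenylcopper is trapped with I2 to give the (Z)-α-iodo amide F6. MeMgBr then converts F6 into 8.

3. Step 9. The α-anilinooxy aldehyde may oligomerise or decompose before the hindered allylboronate adds, and facial selectivity may erode in the one-pot mixture. The fallback sets out from aldehyde 11 and returns at diol 18. Aldehyde 11 is α-oxyaminated with TEMPO under enamine catalysis (the enantiomer of a chiral imidazolidinone catalyst that gives the 9S product, CuCl2, air) to the isolable TEMPO ether F7. After purification, F7 is allylborated with 15 in a separate step to the homoallylic alcohol F8. Zn/AcOH cleaves the N–O bond to diol 18, which is ketalised to 19 as in step 10.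

Further compounds
F1 | step 15 | nitro alcohol: 21 with the formyl group converted to CH(OH)CH2NO2 (epimers at the carbinol) | CC(=O)/C(CC[C@@H](C)CC(=O)OC)=C(C)/C[C@@H]1OC(C)(C)O[C@@H]1[C@@](C)(C=C)C(O)C[N+](=O)[O-]
F2 | step 15 | (E)-nitroalkene analogue of 22 | CC(=O)/C(CC[C@@H](C)CC(=O)OC)=C(C)/C[C@@H]1OC(C)(C)O[C@@H]1[C@@](C)(C=C)/C=C/[N+](=O)[O-]
F3 | step 15 | silyloxy diene analogue of 23 with nitro in place of phenylsulfonyl | C=C(O[Si](C)(C)C(C)(C)C)/C(CC[C@@H](C)CC(=O)OC)=C(C)/C[C@@H]1OC(C)(C)O[C@@H]1[C@@](C)(C=C)/C=C/[N+](=O)[O-]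
F4 | step 15 | nitro cycloadduct analogue of 24 (C6 nitro cis to H5) | CC1(C)O[C@H]2C[C@@]3(C)C(CC[C@@H](C)CC(=O)OC)=C(O[Si](C)(C)C(C)(C)C)C[C@@H]([N+](=O)[O-])[C@@H]3[C@](C)(C=C)[C@H]2O1
F5 | step 3 | N-methoxy-N-methylbut-2-ynamide | CC#CC(=O)N(C)OC
F6 | step 3 | (2Z)-5-(1,3-dioxolan-2-yl)-2-iodo-N-methoxy-N,3-dimethylpent-2-enamide | CON(C)C(=O)/C(I)=C(C)/CCC1OCCO1
F7 | step 9 | methyl (3R,6E,9S)-6-acetyl-3,7-dimethyl-10-oxo-9-[(2,2,6,6-tetramethylpiperidin-1-yl)oxy]dec-6-enoate | CC(=O)/C(CC[C@@H](C)CC(=O)OC)=C(C)/C[C@H](ON1C(C)(C)CCCC1(C)C)C=O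
F8 | step 9 | analogue of 17 with (2,2,6,6-tetramethylpiperidin-1-yl)oxy in place of anilinooxy | CC(=O)/C(CC[C@@H](C)CC(=O)OC)=C(C)/C[C@H](ON1C(C)(C)CCCC1(C)C)[C@H](O)[C@@](C)(C=C)CO[Si](C)(C)C(C)(C)C
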